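**Strategy.** Everything rests on disconnecting, in each trimethylcyclopentane ring, the bond between the gem-dimethyl ring carbon and the neighbouring unsubstituted ring CH2. The precursor is acyclic and already carries the benzylic quaternary stereocentre, an isopropenyl group and a three-carbon chain ending in an aldehyde N-tosylhydrazone. Hydrogen-atom transfer from an iron hydride turns the isopropenyl group into the tertiary radical, which closes 5-exo onto the hydrazone carbon; loss of sulfinate and N2 then leaves that carbon as a bare CH2. One flask thus forms the ring, the second geminal methyl group and a methylene free of functionality. The twofold-symmetric bibenzyl is made last, by oxidative benzylic coupling of two identical monomers and demethylation.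

Key step: step 8

Remark: both quaternary carbons are (S) and the two halves are related by a twofold axis, so the ring closure is run once on a monomer, from which both cyclopentane rings of the target derive.

**Step 1**
Reactants: 1 (3,4-dimethoxytoluene)
Product: 3 ketone 1-(2,3-dimethoxy-5-methylphenyl)ethan-1-one, via aryllithium 2 (not isolated)
Conditions: nBuLi, TMEDA, Et2O, 0 °C to rt; then MeC(O)N(OMe)Me, −78 °C to rt; then H2O
Reagents that add atoms: N-methoxy-N-methylacetamide, CC(=O)N(C)OC
Why: Directed ortho-metalation places lithium at the unhindered ring position ortho to a methoxy group and remote from the methyl group, and acylation of the aryllithium by the Weinreb amide stops at the ketone because the N-methoxy group prevents over-addition.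

**Step 2**
Reactants: 3 (ketone)
Product: 4 alcohol (1S)-1-(2,3-dimethoxy-5-methylphenyl)ethan-1-ol
Conditions: (R)-2-methyl-CBS-oxazaborolidine (10 mol%), BH3·SMe2, THF, 0 °C; then MeOH
Reagents that add atoms: none
Why: In this Corey–Bakshi–Shibata reduction the (R)-oxazaborolidine binds the ketone with the aryl group as the large substituent and delivers hydride to one face, which should set the (S)-carbinol centre.

**Step 3**
Reactants: 4 (alcohol)
Product: 5 carbamate (1S)-1-(2,3-dimethoxy-5-methylphenyl)ethyl N,N-diisopropylcarbamate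
Conditions: iPr2NCOCl, Et3N, CH2Cl2, reflux
Reagents that add atoms: N,N-diisopropylcarbamoyl chloride, CC(C)N(C(C)C)C(Cl)=O
Why: O-Carbamoylation installs the group that later directs the benzylic lithiation and serves as leaving group in the 1,2-metallate shift; the stereocentre is not touched.

**Step 4**
Reactants: 6 ([2-(1,3-dioxolan-2-yl)ethyl]magnesium bromide, commercial THF solution)
Product: 7 boronic ester 2-[2-(1,3-dioxolan-2-yl)ethyl]-4,4,5,5-tetramethyl-1,3,2-dioxaborolane
Conditions: iPrOBpin, THF, −78 °C to rt; then H2O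
Reagents that add atoms: 2-isopropoxy-4,4,5,5-tetramethyl-1,3,2-dioxaborolane, CC(C)OB1OC(C)(C)C(C)(C)O1
Why: Borylation of a Grignard reagent with an alkoxyboronic ester displaces isopropoxide at boron, and the dioxolane is inert to these conditions.

**Step 5**
Reactants: 5 (carbamate); 7 (boronic ester)
Product: 10 tertiary boronic ester 2-[(2S)-2-(2,3-dimethoxy-5-methylphenyl)-4-(1,3-dioxolan-2-yl)butan-2-yl]-4,4,5,5-tetramethyl-1,3,2-dioxaborolane, via lithiated carbamate 8 (not isolated), via boronate complex 9 (not isolated)
Conditions: sBuLi, Et2O, −78 °C; then 7, −78 °C; then MgBr2 in MeOH, −78 °C to rt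
Reagents that add atoms: none
Why: In this lithiation–borylation the carbamate-directed benzylic deprotonation gives a configurationally stable tertiary organolithium with retention, the boronic ester is captured with retention, and the stereospecific 1,2-metallate rearrangement (alkyl migration anti to the carbamate leaving group, assisted by MgBr2/MeOH) transfers the chirality of 5 to the tertiary boronic ester.

**Step 6**
Reactants: 10 (tertiary boronic ester)
Product: 13 alkene 2-[(3S)-3-(2,3-dimethoxy-5-methylphenyl)-3,4-dimethylpent-4-en-1-yl]-1,3-dioxolane, via isopropenyl boronate complex 11 (not isolated), via iodo boronic ester 12 (not isolated)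
Conditions: 2-bromopropene, tBuLi, THF, −78 °C; add 10; then I2 in MeOH, −78 °C; then NaOMe in MeOH, −78 °C to rt
Reagents that add atoms: 2-bromopropene, CC(Br)=C (converted in the flask into isopropenyllithium, [Li]C(C)=C)
Why: In this Zweifel olefination iodine triggers 1,2-migration of the tertiary alkyl group from boron to the alkenyl carbon with retention of configuration, and methoxide-induced anti elimination of boron and iodide gives the isopropenyl-bearing quaternary stereocentre.

**Step 7**
Reactants: 13 (alkene acetal)
Product: 15 hydrazone N'-[(1E,4S)-4-(2,3-dimethoxy-5-methylphenyl)-4,5-dimethylhex-5-en-1-ylidene]-4-methylbenzenesulfonohydrazide, via aldehyde 14 (not isolated)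
Conditions: TsNHNH2, HCl (cat.), THF/H2O, rt
Reagents that add atoms: 4-methylbenzenesulfonohydrazide, Cc1ccc(cc1)S(=O)(=O)NN
Why: Acid-catalysed acetal cleavage and hydrazone condensation run in one pot, so the aldehyde is trapped as it forms and has little chance to undergo an ene reaction with the isopropenyl group.

**Step 8**
Reactants: 15 (hydrazone)
Product: 18 monomer 1,2-dimethoxy-5-methyl-3-[(1S)-1,2,2-trimethylcyclopentyl]benzene, via cyclised sulfonyl hydrazide 16 (not isolated), via diazene 17 (not isolated)
Conditions: Fe(acac)3 (30 mol%), PhSiH3, THF/MeOH, 40 °C; then NaOAc, MeOH, 65 °C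
Reagents that add atoms: none
Why: Fe(acac)3 and PhSiH3 generate an iron hydride that transfers a hydrogen atom to the terminal CH2 of the isopropenyl group (Markovnikov MHAT), which creates the second geminal methyl group and the tertiary radical at the future gem-dimethyl carbon. This nucleophilic radical adds in a 5-exo-trig mode to the carbon of the electron-poor C=N bond of the N-tosylhydrazone, which closes the cyclopentane; the hydrazinyl radical is reduced by divalent iron and protonated to the hydrazide 16. Heating with NaOAc eliminates p-toluenesulfinate to the diazene 17, which loses N2 (the final stage of a Caglioti-type hydrazone reduction), so the attacked carbon ends as an unsubstituted ring CH2. The closest known reaction types are the iron-hydride-initiated reductive coupling of unactivated olefins with sulfonylhydrazones, known in intra- and intermolecular form, and its traceless variant used for olefin hydromethylation. No lasting stereocentre is formed: both epimers of 16 converge on 18 when N2 is lost, and the existing quaternary centre bears no hydrogen and takes no part. The step needs HAT to the 1,1-disubstituted olefin in preference to hydrazone reduction, and ring closure faster than quenching of the radical; the terminal olefin, the gem-disubstituted tether (Thorpe–Ingold effect) and the polarity match of tertiary radical and sulfonylhydrazone should secure both.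

**Step 9**
Reactants: 18 (monomer, two molecules)
Product: 21 dimer 1,2-bis{3,4-dimethoxy-5-[(1S)-1,2,2-trimethylcyclopentyl]phenyl}ethane, via benzylpotassium 19 (not isolated), via benzyl bromide 20 (not isolated)
Conditions: nBuLi, KOtBu, TMP(H), THF, −78 °C; then BrCH2CH2Br (0.5 equiv), −78 °C to rt; then H2O
Reagents that add atoms: none
Why: Lateral (benzylic) metalation with the mixed lithium/potassium amide base under equilibrating conditions is followed by oxidative homocoupling, in which 1,2-dibromoethane converts half of the benzylpotassium into the benzyl bromide that the other half alkylates; the quaternary stereocentres are remote and untouched, and any minor enantiomer should end mainly in the separable meso diastereomer.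

**Step 10**
Reactants: 21 (dimer tetramethyl ether)
Product: 22 target 5,5'-(ethane-1,2-diyl)bis{3-[(1S)-1,2,2-trimethylcyclopentyl]benzene-1,2-diol}
Conditions: BBr3, CH2Cl2, −78 °C to 0 °C; then H2O
Reagents that add atoms: none
Why: BBr3 cleaves the four aryl methyl ethers (Lewis-acid-mediated demethylation), and the all-carbon quaternary centres can neither ionise nor epimerise.

**Compound list**

1 | 3,4-dimethoxytoluene | Cc1ccc(OC)c(OC)c1 | starting material
2 | (2,3-dimethoxy-5-methylphenyl)lithium (not isolated) | [Li]c1cc(C)cc(OC)c1OC | intermediate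
3 | 1-(2,3-dimethoxy-5-methylphenyl)ethan-1-one | CC(=O)c1cc(C)cc(OC)c1OC | intermediate
4 | (1S)-1-(2,3-dimethoxy-5-methylphenyl)ethan-1-ol | C[C@H](O)c1cc(C)cc(OC)c1OC | intermediate
5 | (1S)-1-(2,3-dimethoxy-5-methylphenyl)ethyl N,N-diisopropylcarbamate | C[C@H](OC(=O)N(C(C)C)C(C)C)c1cc(C)cc(OC)c1OC | intermediate
6 | [2-(1,3-dioxolan-2-yl)ethyl]magnesium bromide | Br[Mg]CCC1OCCO1 | starting material
7 | 2-[2-(1,3-dioxolan-2-yl)ethyl]-4,4,5,5-tetramethyl-1,3,2-dioxaborolane | CC1(C)OB(CCC2OCCO2)OC1(C)C | intermediate
8 | [(1S)-1-(diisopropylcarbamoyloxy)-1-(2,3-dimethoxy-5-methylphenyl)ethyl]lithium (not isolated) | C[C@]([Li])(OC(=O)N(C(C)C)C(C)C)c1cc(C)cc(OC)c1OC | intermediate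
9 | lithium boronate complex of 8 and 7, boron bound with retention (not isolated) | C[C@]([B-]1(CCC2OCCO2)OC(C)(C)C(C)(C)O1)(OC(=O)N(C(C)C)C(C)C)c1cc(C)cc(OC)c1OC.[Li+] | intermediate
10 | 2-[(2S)-2-(2,3-dimethoxy-5-methylphenyl)-4-(1,3-dioxolan-2-yl)butan-2-yl]-4,4,5,5-tetramethyl-1,3,2-dioxaborolane | C[C@@](B1OC(C)(C)C(C)(C)O1)(CCC1OCCO1)c1cc(C)cc(OC)c1OC | intermediate
11 | lithium isopropenyl boronate complex of 10 (not isolated) | C[C@@]([B-]1(C(C)=C)OC(C)(C)C(C)(C)O1)(CCC1OCCO1)c1cc(C)cc(OC)c1OC.[Li+] | intermediate
12 | 2-[(3S)-3-(2,3-dimethoxy-5-methylphenyl)-5-(1,3-dioxolan-2-yl)-1-iodo-2,3-dimethylpentan-2-yl]-4,4,5,5-tetramethyl-1,3,2-dioxaborolane, both epimers at C2 (not isolated) | C[C@@](C(C)(CI)B1OC(C)(C)C(C)(C)O1)(CCC1OCCO1)c1cc(C)cc(OC)c1OC | intermediate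
13 | 2-[(3S)-3-(2,3-dimethoxy-5-methylphenyl)-3,4-dimethylpent-4-en-1-yl]-1,3-dioxolane | C[C@@](C(C)=C)(CCC1OCCO1)c1cc(C)cc(OC)c1OC | intermediate
14 | (4S)-4-(2,3-dimethoxy-5-methylphenyl)-4,5-dimethylhex-5-enal (not isolated) | C[C@@](C(C)=C)(CCC=O)c1cc(C)cc(OC)c1OC | intermediate
15 | N'-[(1E,4S)-4-(2,3-dimethoxy-5-methylphenyl)-4,5-dimethylhex-5-en-1-ylidene]-4-methylbenzenesulfonohydrazide | C[C@@](C(C)=C)(CC/C=N/NS(=O)(=O)c1ccc(C)cc1)c1cc(C)cc(OC)c1OC | intermediate
16 | N'-[(3S)-3-(2,3-dimethoxy-5-methylphenyl)-2,2,3-trimethylcyclopentyl]-4-methylbenzenesulfonohydrazide, both epimers at C1 (not isolated) | CC1(C)C(NNS(=O)(=O)c2ccc(C)cc2)CC[C@]1(C)c1cc(C)cc(OC)c1OC | intermediate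
17 | [(3S)-3-(2,3-dimethoxy-5-methylphenyl)-2,2,3-trimethylcyclopentyl]diazene (not isolated) | CC1(C)C(N=N)CC[C@]1(C)c1cc(C)cc(OC)c1OC | intermediate
18 | 1,2-dimethoxy-5-methyl-3-[(1S)-1,2,2-trimethylcyclopentyl]benzene | CC1(C)CCC[C@]1(C)c1cc(C)cc(OC)c1OC | intermediate
19 | {3,4-dimethoxy-5-[(1S)-1,2,2-trimethylcyclopentyl]benzyl}potassium (not isolated) | CC1(C)CCC[C@]1(C)c1cc(C[K])cc(OC)c1OC | intermediate
20 | 5-(bromomethyl)-1,2-dimethoxy-3-[(1S)-1,2,2-trimethylcyclopentyl]benzene (not isolated) | CC1(C)CCC[C@]1(C)c1cc(CBr)cc(OC)c1OC | intermediate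
21 | 1,2-bis{3,4-dimethoxy-5-[(1S)-1,2,2-trimethylcyclopentyl]phenyl}ethane | CC1(C)CCC[C@]1(C)c1cc(CCc2cc(OC)c(OC)c([C@@]3(C)CCCC3(C)C)c2)cc(OC)c1OC | intermediate
22 | 5,5'-(ethane-1,2-diyl)bis{3-[(1S)-1,2,2-trimethylcyclopentyl]benzene-1,2-diol} | CC1(C)CCC[C@]1(C)c1cc(CCc2cc(O)c(O)c([C@@]3(C)CCCC3(C)C)c2)cc(O)c1O | target

**Step count.** Total: 10 steps. Longest linear sequence: 9 steps (steps 1–3 and 5–10, from 3,4-dimethoxytoluene); step 4 is a one-step branch.

**Steps most likely to fail**

Step 8. The tertiary radical may be reduced before it cyclises (net hydrogenation of the isopropenyl group), or the hydrazone may be reduced first. The same bond would then be closed by an anionic instead of a radical reaction. The fallback sets out from 13. Aqueous HCl in THF would give the aldehyde 14, now isolated. NaBH4 in MeOH would reduce it to the alcohol (4S)-4-(2,3-dimethoxy-5-methylphenyl)-4,5-dimethylhex-5-en-1-ol F1. I2, PPh3 and imidazole would convert this into the iodide 1-[(3S)-6-iodo-2,3-dimethylhex-1-en-3-yl]-2,3-dimethoxy-5-methylbenzene F2. Iodine–lithium exchange with tBuLi in pentane/Et2O at −78 °C would give the primary alkyllithium [(4S)-4-(2,3-dimethoxy-5-methylphenyl)-4,5-dimethylhex-5-en-1-yl]lithium F3. On addition of TMEDA and warming, F3 should add 5-exo across the isopropenyl group (intramolecular carbolithiation) to give the neopentyl-type organolithium {[(2S)-2-(2,3-dimethoxy-5-methylphenyl)-1,2-dimethylcyclopentyl]methyl}lithium F4. Quenching with MeOH turns the CH2Li group into the second geminal methyl group, and the route is rejoined at 18.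

Step 9. Deprotonation may occur at the ring position ortho to a methoxy group instead of at the methyl group, or the benzyl anion may be alkylated by the oxidant. The ethane bridge would then be built by reductive carbonyl coupling instead of carbanion coupling. The fallback sets out from 18. Benzylic oxidation with IBX in DMSO at 85 °C would give the aldehyde 3,4-dimethoxy-5-[(1S)-1,2,2-trimethylcyclopentyl]benzaldehyde F5. McMurry coupling (TiCl4, Zn, THF, reflux) would give the stilbene (E)-1,2-bis{3,4-dimethoxy-5-[(1S)-1,2,2-trimethylcyclopentyl]phenyl}ethene F6. Hydrogenation (H2, Pd/C, EtOAc) returns to 21.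

Step 5. The boronate complex of the hindered, electron-rich benzylic carbanion may dissociate before the 1,2-shift, which would erode stereochemical fidelity, or the shift may stall. The quaternary centre would then be set by a catalyst-controlled allylic substitution instead of a stereospecific rearrangement. The fallback sets out from 3. Vinylmagnesium bromide in THF would give the racemic tertiary allylic alcohol 2-(2,3-dimethoxy-5-methylphenyl)but-3-en-2-ol F7. SOCl2 in Et2O at 0 °C would convert it, with allylic transposition, into the primary allylic chloride 1-[(2E)-4-chlorobut-2-en-2-yl]-2,3-dimethoxy-5-methylbenzene F8. Copper-catalysed enantioselective SN2' alkylation with Grignard reagent 6 (CuBr·SMe2, chiral phosphoramidite ligand of the enantiomeric series that leads to the (S)-product, CH2Cl2, −78 °C) would give the vinyl compound 2-[(3S)-3-(2,3-dimethoxy-5-methylphenyl)-3-methylpent-4-en-1-yl]-1,3-dioxolane F9. Wacker oxidation under non-acidic conditions (Pd(quinox)Cl2, AgSbF6, aqueous tBuOOH, CH2Cl2) would give the methyl ketone (3R)-3-(2,3-dimethoxy-5-methylphenyl)-5-(1,3-dioxolan-2-yl)-3-methylpentan-2-one F10. Wittig methylenation (Ph3PCH3Br, KOtBu, toluene, 80 °C) returns to 13.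

**Further compounds**

F1 | step 8 | (4S)-4-(2,3-dimethoxy-5-methylphenyl)-4,5-dimethylhex-5-en-1-ol | C[C@@](C(C)=C)(CCCO)c1cc(C)cc(OC)c1OC
F2 | step 8 | 1-[(3S)-6-iodo-2,3-dimethylhex-1-en-3-yl]-2,3-dimethoxy-5-methylbenzene | C[C@@](C(C)=C)(CCCI)c1cc(C)cc(OC)c1OC
F3 | step 8 | [(4S)-4-(2,3-dimethoxy-5-methylphenyl)-4,5-dimethylhex-5-en-1-yl]lithium | C[C@@](C(C)=C)(CCC[Li])c1cc(C)cc(OC)c1OC
F4 | step 8 | {[(2S)-2-(2,3-dimethoxy-5-methylphenyl)-1,2-dimethylcyclopentyl]methyl}lithium | [Li]CC1(C)CCC[C@]1(C)c1cc(C)cc(OC)c1OC
F5 | step 9 | 3,4-dimethoxy-5-[(1S)-1,2,2-trimethylcyclopentyl]benzaldehyde | CC1(C)CCC[C@]1(C)c1cc(C=O)cc(OC)c1OC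
F6 | step 9 | (E)-1,2-bis{3,4-dimethoxy-5-[(1S)-1,2,2-trimethylcyclopentyl]phenyl}ethene | CC1(C)CCC[C@]1(C)c1cc(/C=C/c2cc(OC)c(OC)c([C@@]3(C)CCCC3(C)C)c2)cc(OC)c1OC
F7 | step 5 | 2-(2,3-dimethoxy-5-methylphenyl)but-3-en-2-ol (racemic) | C=CC(C)(O)c1cc(C)cc(OC)c1OC
F8 | step 5 | 1-[(2E)-4-chlorobut-2-en-2-yl]-2,3-dimethoxy-5-methylbenzene | C/C(=C\CCl)c1cc(C)cc(OC)c1OC
F9 | step 5 | 2-[(3S)-3-(2,3-dimethoxy-5-methylphenyl)-3-methylpent-4-en-1-yl]-1,3-dioxolane | C[C@@](C=C)(CCC1OCCO1)c1cc(C)cc(OC)c1OC
F10 | step 5 | (3R)-3-(2,3-dimethoxy-5-methylphenyl)-5-(1,3-dioxolan-2-yl)-3-methylpentan-2-one | C[C@@](C(C)=O)(CCC1OCCO1)c1cc(C)cc(OC)c1OC
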